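**Retrosynthetic overview**

1. Numbering: ring C1 (C=O), C2=C3, C4 (OAc), C5 (tertiary carbinol), side-chain carbinol C6. The last disconnections are the C6 silyl ether and the C4 acetate, leading back to a C6-silylated C4,C5-diol.
2. Key disconnection: the cyclopentenone is contracted out of a 3-substituted 4H-pyran-4-one. Light joins the two carbons flanking the ring oxygen (target C3–C4), water is captured at the substituted oxyallyl terminus (C5–O), and the ring oxygen ends as the C4 hydroxyl.
3. Feature on which this rests: the trans C4–O/C5–O pair on the five-membered ring, next to the C1 ketone and C2=C3 alkene, with the C5 tertiary carbinol carrying C6.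
4. Pyranone precursor: the C3–C6 bond comes from 3-bromo-4H-pyran-4-one and pentadecanal (chromium/nickel coupling). C6 is then set (S) by oxidation and oxazaborolidine-catalysed reduction, followed by silylation.
5. Ring order: the pyranone ring is bought; the only ring of the target, the carbocycle, is formed in the key step.

Key step: step 6

Remark: the target is (4R,5S,6S) with the C4 and C5 oxygens trans. C5 is labelled R in the two silyl-protected cyclopentenones only because the silyloxy group changes the ranking of C4 and C6; the geometry is the same. Water capture anti to the epoxide is assumed, as in the known solvent-trapped pyranone contractions.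

**Route**

Step 1
Reactants: 1 4H-pyran-4-one
Product: 3 3-bromo-4H-pyran-4-one, via trans-2,3-dibromide 2 (not isolated)
Conditions: Br2 (1.0 equiv), CH2Cl2, 0 °C; then Et3N, 0 °C to rt
Reagents that add atoms: bromine, BrBr
Why: Bromine adds across the C2=C3 enol-ether double bond and triethylamine removes HBr from the dibromide (α-bromination of an enone by addition–elimination), which should return the pyranone with bromine at C3, one equivalent of bromine limiting 3,5-dibromination.

Step 2
Reactants: 3 3-bromo-4H-pyran-4-one; 4 pentadecanal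
Product: 6 rac-3-(1-hydroxypentadecyl)-4H-pyran-4-one, via alkenylchromium dichloride 5 (not isolated)
Conditions: CrCl2 (4 equiv), NiCl2 (2 mol %), DMF, rt
Reagents that add atoms: none
Why: Nozaki–Hiyama–Kishi coupling, in which zerovalent nickel formed in the flask inserts into the electron-poor C3–Br bond, the alkenyl group passes to trivalent chromium and the alkenylchromium adds to the aldehyde only, leaving the vinylogous-ester carbonyl alone; the carbinol is formed racemic here and is set in steps 3 and 4.

Step 3
Reactants: 6 rac-3-(1-hydroxypentadecyl)-4H-pyran-4-one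
Product: 7 3-pentadecanoyl-4H-pyran-4-one
Conditions: Dess–Martin periodinane, CH2Cl2, 0 °C to rt
Reagents that add atoms: none
Why: Dess–Martin oxidation should convert the secondary allylic-type alcohol into the ketone under neutral, non-nucleophilic conditions that the electrophilic C2 position of the acylpyranone tolerates, and it erases the unselective centre.

Step 4
Reactants: 7 3-pentadecanoyl-4H-pyran-4-one
Product: 8 3-[(1S)-1-hydroxypentadecyl]-4H-pyran-4-one
Conditions: (R)-2-methyl-CBS-oxazaborolidine (0.2 equiv), catecholborane (1.5 equiv), toluene, −78 °C; then MeOH, aq. NaHCO3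
Reagents that add atoms: none
Why: Corey–Bakshi–Shibata reduction, in which the oxazaborolidine binds the side-chain ketone on the lone pair remote from the branched sp2 pyranonyl group (the large group) and catecholborane delivers hydride to one face, which with the (R)-catalyst should give the (S)-carbinol (mirror image of the (S)-catalyst/acetophenone case); a catalysed borane 1,2-reduction at low temperature is chosen because it should spare the doubly activated C2=C3 bond and the ring carbonyl.

Step 5
Reactants: 8 3-[(1S)-1-hydroxypentadecyl]-4H-pyran-4-one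
Product: 9 3-[(1S)-1-(tert-butyldimethylsilyloxy)pentadecyl]-4H-pyran-4-one
Conditions: TBSCl, imidazole, DMF, rt
Reagents that add atoms: tert-butyldimethylsilyl chloride, CC(C)(C)[Si](C)(C)Cl
Why: Imidazole-mediated silylation of the secondary alcohol; the silyl ether removes the hydrogen-bond donor at C6 for the key step and later lets the C4 hydroxyl be acetylated alone.

Step 6
Reactants: 9 3-[(1S)-1-(tert-butyldimethylsilyloxy)pentadecyl]-4H-pyran-4-one
Product: 12 (4R,5R)-4,5-dihydroxy-5-[(1S)-1-(tert-butyldimethylsilyloxy)pentadecyl]cyclopent-2-en-1-one, via oxyallyl zwitterion 10 (not isolated), via epoxy enol 11 (not isolated)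
Conditions: hν (254 nm, quartz), degassed MeCN/H2O 3:1, 1 mM, rt, to partial conversion (recovered 9 recycled)
Reagents that add atoms: water, O
Why: Excitation of the cross-conjugated dienone bonds pyranone C2 to C6 across the ring oxygen (formally a disrotatory 4π closure of the excited dienone, the oxygen counterpart of the type A cyclohexadienone rearrangement), which closes the five-membered carbocycle transannularly and leaves the ring oxygen as a fused epoxide in oxyallyl zwitterion 10. The closest known reaction is the photochemical ring contraction of alkyl-substituted 4H-pyran-4-ones with capture of this zwitterion by a hydroxylic solvent to give trans-4,5-dioxygenated cyclopent-2-enones. Water adds to the oxyallyl terminus that carries the side chain, the only fully substituted terminus and so the site of greater cationic character, and enol 11 then opens the epoxide by vinylogous β-elimination, which restores the enone and turns the former ring oxygen into the C4 hydroxyl. C4 is fixed by the face on which the epoxide sits and C5 by the approach of water anti to that epoxide, so the C4–O/C5–O pair must be trans. Because closure to 10 is reversible, the sense of the new ring relative to C6 is decided at capture: with the C6–O bond in the plane of the oxyallyl unit and turned away from the oxido oxygen (a dipole-minimised arrangement that a silyl ether, unlike a free hydroxyl, cannot override by hydrogen bonding), water meets the C6 hydrogen and not the tetradecyl chain only on the face that leads to 12. The step thus needs terminus selectivity, secured by the substituent at pyranone C3, and facial selectivity with respect to C6, which rests on this conformational bias of the silyloxy group and is the untested part of the step.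

Step 7
Reactants: 12 (4R,5R)-4,5-dihydroxy-5-[(1S)-1-(tert-butyldimethylsilyloxy)pentadecyl]cyclopent-2-en-1-one
Product: 13 (1R,5R)-5-[(1S)-1-(tert-butyldimethylsilyloxy)pentadecyl]-5-hydroxy-4-oxocyclopent-2-en-1-yl acetate
Conditions: Ac2O (1.5 equiv), pyridine, CH2Cl2, 0 °C
Reagents that add atoms: acetic anhydride, CC(=O)OC(C)=O
Why: Pyridine-mediated acylation should take place at the secondary allylic C4 hydroxyl and not at the hindered tertiary C5 hydroxyl, and because C5 bears no hydrogen the 4-acetoxy enone cannot eliminate acetic acid.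

Step 8
Reactants: 13 (1R,5R)-5-[(1S)-1-(tert-butyldimethylsilyloxy)pentadecyl]-5-hydroxy-4-oxocyclopent-2-en-1-yl acetate
Product: 14 (1R,5S)-5-hydroxy-5-[(1S)-1-hydroxypentadecyl]-4-oxocyclopent-2-en-1-yl acetate
Conditions: HF·pyridine, pyridine, THF, 0 °C to rt
Reagents that add atoms: none
Why: Fluoride-mediated Si–O cleavage under buffered acidic conditions should free the C6 hydroxyl, and the absence of base suppresses 1,3-acyl migration from the C4 oxygen to the cis-disposed C6 oxygen.

**Compound list**

1 | 4H-pyran-4-one | O=C1C=COC=C1 | starting material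
2 | trans-2,3-dibromo-2,3-dihydro-4H-pyran-4-one (racemic, one enantiomer drawn) | O=C1C=CO[C@H](Br)[C@H]1Br | intermediate
3 | 3-bromo-4H-pyran-4-one | O=C1C=COC=C1Br | intermediate
4 | pentadecanal | CCCCCCCCCCCCCCC=O | starting material
5 | dichloro(4-oxo-4H-pyran-3-yl)chromium (trivalent chromium, DMF-solvated) | O=C1C=COC=C1[Cr](Cl)Cl | intermediate
6 | rac-3-(1-hydroxypentadecyl)-4H-pyran-4-one | CCCCCCCCCCCCCCC(O)C1=COC=CC1=O | intermediate
7 | 3-pentadecanoyl-4H-pyran-4-one | CCCCCCCCCCCCCCC(=O)C1=COC=CC1=O | intermediate
8 | 3-[(1S)-1-hydroxypentadecyl]-4H-pyran-4-one | CCCCCCCCCCCCCC[C@H](O)C1=COC=CC1=O | intermediate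
9 | 3-[(1S)-1-(tert-butyldimethylsilyloxy)pentadecyl]-4H-pyran-4-one | CCCCCCCCCCCCCC[C@H](O[Si](C)(C)C(C)(C)C)C1=COC=CC1=O | intermediate
10 | 2-[(1S)-1-(tert-butyldimethylsilyloxy)pentadecyl]-6-oxabicyclo[3.1.0]hex-3-en-2-ylium-3-olate (oxyallyl zwitterion, epoxide on the face that becomes the C4–O face) | CCCCCCCCCCCCCC[C@H](O[Si](C)(C)C(C)(C)C)[C+]1C([O-])=C[C@H]2O[C@@H]12 | intermediate
11 | 2-[(1S)-1-(tert-butyldimethylsilyloxy)pentadecyl]-6-oxabicyclo[3.1.0]hex-3-ene-2,3-diol (C2 hydroxyl anti to the epoxide) | CCCCCCCCCCCCCC[C@H](O[Si](C)(C)C(C)(C)C)[C@@]1(O)C(O)=C[C@H]2O[C@@H]12 | intermediate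
12 | (4R,5R)-4,5-dihydroxy-5-[(1S)-1-(tert-butyldimethylsilyloxy)pentadecyl]cyclopent-2-en-1-one | CCCCCCCCCCCCCC[C@H](O[Si](C)(C)C(C)(C)C)[C@@]1(O)C(=O)C=C[C@H]1O | intermediate
13 | (1R,5R)-5-[(1S)-1-(tert-butyldimethylsilyloxy)pentadecyl]-5-hydroxy-4-oxocyclopent-2-en-1-yl acetate | CCCCCCCCCCCCCC[C@H](O[Si](C)(C)C(C)(C)C)[C@@]1(O)C(=O)C=C[C@H]1OC(C)=O | intermediate
14 | (1R,5S)-5-hydroxy-5-[(1S)-1-hydroxypentadecyl]-4-oxocyclopent-2-en-1-yl acetate | CCCCCCCCCCCCCC[C@H](O)[C@@]1(O)C(=O)C=C[C@H]1OC(C)=O | target

**Step count**

Total steps: 8. Longest linear sequence: 8 steps, from 4H-pyran-4-one 1.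

**Steps most likely to fail**

Step 6 (photochemical contraction). Three processes may go wrong:
- water capture at the unsubstituted oxyallyl terminus, since the silyloxy group inductively weakens the cationic character at the substituted one;
- poor facial selectivity of the capture relative to C6;
- epoxide migration in the zwitterion, or secondary photolysis of the enone, before or after capture.

Fallback, without photochemistry, setting out from pentadecanal 4 and coming back at the target 14. The lithium enolate of commercial (S)-4-(tert-butyldimethylsilyloxy)cyclopent-2-en-1-one (O=C1C=C[C@H](C1)O[Si](C)(C)C(C)(C)C; LiN(i-Pr)2, THF, −78 °C) would be added to 4 to give the 4,5-trans aldol adduct (4R,5S)-4-(tert-butyldimethylsilyloxy)-5-(1-hydroxypentadecyl)cyclopent-2-en-1-one F1 as a carbinol mixture. Mesylation (MsCl, Et3N) to the methanesulfonate of this aldol adduct F2 and elimination with DBU should give (4R,5E)-4-(tert-butyldimethylsilyloxy)-5-pentadecylidenecyclopent-2-en-1-one F3. Dihydroxylation of the exocyclic trisubstituted alkene (OsO4 cat., NMO, acetone/H2O), syn and anti to the neighbouring silyloxy group, would set C5 and C6 together and should give (4R,5S)-4-(tert-butyldimethylsilyloxy)-5-hydroxy-5-[(1S)-1-hydroxypentadecyl]cyclopent-2-en-1-one F4. Acetonide formation (2,2-dimethoxypropane, PPTS) gives the 5,6-O-isopropylidene acetal of this diol F5; HF·pyridine then frees the C4 hydroxyl to give the 4-hydroxy acetonide F6; Ac2O/pyridine gives the 4-acetoxy acetonide F7; and aqueous acetic acid removes the acetonide to give 14.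

Step 4 (asymmetric reduction). Hydride may be delivered to C2 of the doubly activated C2=C3 bond or to the ring carbonyl, or the enantioselectivity may be low if the catalyst binds the more basic pyranone oxygen.

Fallback by resolution, setting out from racemic alcohol 6 (steps 3 and 4 omitted) and coming back at 8. Acylation with (1S)-(−)-camphanic chloride (pyridine, DMAP, CH2Cl2) gives the diastereomeric esters (1S)-1-(4-oxo-4H-pyran-3-yl)pentadecyl (1S,4R)-camphanate F8 and (1R)-1-(4-oxo-4H-pyran-3-yl)pentadecyl (1S,4R)-camphanate F9, to be separated by chromatography or crystallisation. Methanolysis of F8 (K2CO3, MeOH, 0 °C) gives 8.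

Step 2 (chromium/nickel coupling). Oxidative addition or transmetalation at the α-bromo enone may be sluggish, and reductive debromination or homocoupling may compete.

Fallback by building the acylpyranone ring, setting out from pentadecanal 4 (steps 1 to 3 omitted) and coming back at ketone 7. Aldol addition of the lithium enolate of acetone (LiN(i-Pr)2, THF, −78 °C) gives rac-4-hydroxyoctadecan-2-one F10. Dess–Martin oxidation gives octadecane-2,4-dione F11. Heating with excess N,N-dimethylformamide dimethyl acetal gives the bis(enaminone) (1E)-1-(dimethylamino)-4-[(dimethylamino)methylidene]nonadec-1-ene-3,5-dione F12. Aqueous HCl in THF then closes it to 7 with loss of dimethylamine.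

**Further compounds**

F1 | step 6 | (4R,5S)-4-(tert-butyldimethylsilyloxy)-5-(1-hydroxypentadecyl)cyclopent-2-en-1-one (carbinol mixture) | CCCCCCCCCCCCCCC(O)[C@@H]1C(=O)C=C[C@H]1O[Si](C)(C)C(C)(C)C
F2 | step 6 | methanesulfonate of F1 | CCCCCCCCCCCCCCC(OS(C)(=O)=O)[C@@H]1C(=O)C=C[C@H]1O[Si](C)(C)C(C)(C)C
F3 | step 6 | (4R,5E)-4-(tert-butyldimethylsilyloxy)-5-pentadecylidenecyclopent-2-en-1-one | CCCCCCCCCCCCCC/C=C1/C(=O)C=C[C@H]1O[Si](C)(C)C(C)(C)C
F4 | step 6 | (4R,5S)-4-(tert-butyldimethylsilyloxy)-5-hydroxy-5-[(1S)-1-hydroxypentadecyl]cyclopent-2-en-1-one | CCCCCCCCCCCCCC[C@H](O)[C@@]1(O)C(=O)C=C[C@H]1O[Si](C)(C)C(C)(C)C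
F5 | step 6 | 5,6-O-isopropylidene acetal of F4 | CCCCCCCCCCCCCC[C@@H]1OC(C)(C)O[C@@]12C(=O)C=C[C@H]2O[Si](C)(C)C(C)(C)C
F6 | step 6 | 4-hydroxy acetonide (F5 without the silyl group) | CCCCCCCCCCCCCC[C@@H]1OC(C)(C)O[C@@]12C(=O)C=C[C@H]2O
F7 | step 6 | 4-acetoxy acetonide (5,6-O-isopropylidene acetal of 14) | CCCCCCCCCCCCCC[C@@H]1OC(C)(C)O[C@@]12C(=O)C=C[C@H]2OC(C)=O
F8 | step 4 | (1S)-1-(4-oxo-4H-pyran-3-yl)pentadecyl (1S,4R)-camphanate | CCCCCCCCCCCCCC[C@H](OC(=O)[C@@]12CC[C@@](C)(C(=O)O1)C2(C)C)C1=COC=CC1=O
F9 | step 4 | (1R)-1-(4-oxo-4H-pyran-3-yl)pentadecyl (1S,4R)-camphanate | CCCCCCCCCCCCCC[C@@H](OC(=O)[C@@]12CC[C@@](C)(C(=O)O1)C2(C)C)C1=COC=CC1=O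
F10 | step 2 | rac-4-hydroxyoctadecan-2-one | CCCCCCCCCCCCCCC(O)CC(C)=O
F11 | step 2 | octadecane-2,4-dione | CCCCCCCCCCCCCCC(=O)CC(C)=O
F12 | step 2 | (1E)-1-(dimethylamino)-4-[(dimethylamino)methylidene]nonadec-1-ene-3,5-dione | CCCCCCCCCCCCCCC(=O)C(=CN(C)C)C(=O)/C=C/N(C)C
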